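**Retrosynthetic overview**

1. Target 16 ← 15 ← 14 ← diol 10: the phenol is unmasked last, and the C3 tertiary acetate is installed after the C4 coumarate, so the finished diester never has a free hydroxyl next to an ester.
2. Diol 10 ← silyl ether 9 ← ketone 5 plus two CH2 units from trimethylsulfonium iodide 6: one flask forms C2–C3, then C1–C2 and the C1=C2 vinyl group, and sets C3.
3. Feature the strategy rests on: the acyclic chain C3(CH3)–C4–C5–C6=C7(CH3)–C8 is the carbon skeleton of 6-methylhept-5-en-2-one. The target adds only the oxygen at C4 and the vinyl carbons C1=C2 on the ketone carbon C3. The only ring, the phenol ring of the coumaroyl ester, is bought.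
4. Ketone 5 ← 4 ← 3 ← sulcatone 1 + nitrosobenzene 2, by D-proline α-aminoxylation at the internal α-CH2, which sets C4 as S.
5. Ring formation: no ring of the target is built. The only ring closed is a transient oxirane (O, C2, C3) in the key step, and it is opened again in the same flask.

Key step: step 4

Remark: locants follow the 3,7-dimethylocta-1,6-diene chain and the target is the (3R,4S) diester; in step 2 the anilino fragment is assumed to leave as azobenzene, the redox-neutral outcome of the N–O cleavage.

**Route**

Step 1
Reactants: 1 6-methylhept-5-en-2-one (sulcatone, in excess); 2 nitrosobenzene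
Product: 3 (3S)-6-methyl-3-(phenylaminooxy)hept-5-en-2-one
Conditions: D-proline (20 mol %), DMSO, rt, slow addition of 2 to 1 (5–10 equiv)
Reagents that add atoms: none
Why: Proline-catalysed α-aminoxylation through the more substituted (E)-enamine of the methyl ketone, in which the carboxylic acid protonates the nitroso nitrogen and delivers its oxygen to one enamine face; D-proline gives the mirror image of the L-proline outcome and should set C4 (ketone C3) as S, while excess ketone and slow addition hold back N-attack and double oxidation.

Step 2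
Reactants: 3 (3S)-6-methyl-3-(phenylaminooxy)hept-5-en-2-one
Product: 4 (3S)-3-hydroxy-6-methylhept-5-en-2-one
Conditions: CuSO4·5H2O (30 mol %), MeOH, 0 °C
Reagents that add atoms: none
Why: Copper-catalysed N–O bond cleavage of an O-alkyl-N-arylhydroxylamine is the standard mild unmasking of aminoxylation products and should leave the ketone, the trisubstituted alkene and the α-stereocentre untouched.

Step 3
Reactants: 4 (3S)-3-hydroxy-6-methylhept-5-en-2-one
Product: 5 (3S)-3-(tert-butyldimethylsilyloxy)-6-methylhept-5-en-2-one
Conditions: TBSCl, imidazole, DMF, 0 °C → rt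
Reagents that add atoms: tert-butyldimethylsilyl chloride, CC(C)(C)[Si](C)(C)Cl
Why: Imidazole-promoted silylation of a secondary alcohol is too weakly basic to enolise the α-ketol, so the stereocentre should be kept, and it installs the bulky non-chelating group that the key step needs.

Step 4
Reactants: 5 (3S)-3-(tert-butyldimethylsilyloxy)-6-methylhept-5-en-2-one; 6 trimethylsulfonium iodide
Product: 9 (3R,4S)-4-(tert-butyldimethylsilyloxy)-3,7-dimethylocta-1,6-dien-3-ol, via oxirane 7 (not isolated), via sulfonium alkoxide 8 (not isolated)
Conditions: 6 (5 equiv), n-BuLi (4.8 equiv), THF, −10 °C; then 5, −10 °C → rt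
Reagents that add atoms: none
Why: Dimethylsulfonium methylide adds irreversibly to the C3 carbonyl and the resulting alkoxide expels Me2S to form C2–C3 as part of oxirane 7; a second ylide opens 7 by SN2 attack at its unsubstituted CH2, forming C1–C2 and sulfonium alkoxide 8. Further ylide deprotonates an S-methyl group of 8, and the new ylide carbon removes a C2 hydrogen through a five-membered syn transition state, releasing Me2S and giving the C1=C2 vinyl group and the tertiary alkoxide of 9. The closest known chemistry is the Corey–Chaykovsky epoxidation of ketones joined to the dimethylsulfonium methylide homologation of epoxides to allylic alcohols, run here in one flask with excess ylide. The only ring closed is the transient oxirane, by a 3-exo-tet displacement, and it does not survive. The new C3 stereocentre is set in the first addition under the polar Felkin–Anh model: the C4–OSi bond stands perpendicular to the carbonyl plane and anti to the incoming ylide, which passes H-4 while C5 sits near the carbonyl oxygen, so (4S) should give (3R), the 3,4-anti diol pattern and the opposite of chelate control. The step needs this face selectivity and addition faster than enolisation toward C4; the bulky, poorly coordinating silyl ether in THF rules out chelation, the high nucleophilicity of the ylide at −10 °C favours addition, and any silyl shift between the two oxygens is harmless because both are freed in step 5.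

Step 5
Reactants: 9 (3R,4S)-4-(tert-butyldimethylsilyloxy)-3,7-dimethylocta-1,6-dien-3-ol
Product: 10 (3R,4S)-3,7-dimethylocta-1,6-diene-3,4-diol
Conditions: Bu4NF, THF, 0 °C → rt
Reagents that add atoms: none
Why: Fluoride-driven desilylation (Si–F bond formation) meets nothing else that is base- or fluoride-labile in 9 and does not touch either carbinol stereocentre.

Step 6
Reactants: 11 p-coumaric acid
Product: 13 (E)-3-[4-(tert-butyldimethylsilyloxy)phenyl]prop-2-enoic acid, via bis-silyl derivative 12 (not isolated)
Conditions: TBSCl (2.4 equiv), imidazole, DMF, rt; then AcOH/THF/H2O, rt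
Reagents that add atoms: tert-butyldimethylsilyl chloride, CC(C)(C)[Si](C)(C)Cl
Why: Exhaustive silylation followed by selective hydrolysis of the far more labile silyl ester should leave the aryl silyl ether, giving a phenol-masked acid that cannot self-condense during coupling.

Step 7
Reactants: 10 (3R,4S)-3,7-dimethylocta-1,6-diene-3,4-diol; 13 (E)-3-[4-(tert-butyldimethylsilyloxy)phenyl]prop-2-enoic acid
Product: 14 (3R,4S)-3-hydroxy-3,7-dimethylocta-1,6-dien-4-yl (E)-3-[4-(tert-butyldimethylsilyloxy)phenyl]prop-2-enoate
Conditions: EDC·HCl, DMAP, CH2Cl2, 0 °C → rt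
Reagents that add atoms: none
Why: Steglich esterification with about one equivalent of acid should acylate the secondary C4 hydroxyl only, because the tertiary allylic C3 hydroxyl is too hindered to compete at this temperature.

Step 8
Reactants: 14 (3R,4S)-3-hydroxy-3,7-dimethylocta-1,6-dien-4-yl (E)-3-[4-(tert-butyldimethylsilyloxy)phenyl]prop-2-enoate
Product: 15 (3R,4S)-3-acetoxy-3,7-dimethylocta-1,6-dien-4-yl (E)-3-[4-(tert-butyldimethylsilyloxy)phenyl]prop-2-enoate
Conditions: Ac2O, Et3N, DMAP, CH2Cl2, rt → 35 °C
Reagents that add atoms: acetic anhydride, CC(=O)OC(C)=O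
Why: DMAP-catalysed acylation with acetic anhydride is the standard way to esterify tertiary alcohols, and the cinnamate, the aryl silyl ether and both stereocentres should tolerate the mildly basic medium.

Step 9
Reactants: 15 (3R,4S)-3-acetoxy-3,7-dimethylocta-1,6-dien-4-yl (E)-3-[4-(tert-butyldimethylsilyloxy)phenyl]prop-2-enoate
Product: 16 (3R,4S)-3-acetoxy-3,7-dimethylocta-1,6-dien-4-yl (E)-3-(4-hydroxyphenyl)prop-2-enoate (target)
Conditions: Bu4NF/AcOH (1:1), THF, 0 °C
Reagents that add atoms: none
Why: Aryl silyl ethers are cleaved by fluoride within minutes at 0 °C, and the acetic acid buffer keeps the liberated phenol protonated so that neither ester should be hydrolysed or transacylated.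

**Compound list**

1 | 6-methylhept-5-en-2-one (sulcatone) | CC(=O)CCC=C(C)C | starting material
2 | nitrosobenzene | O=Nc1ccccc1 | starting material
3 | (3S)-6-methyl-3-(phenylaminooxy)hept-5-en-2-one | CC(=O)[C@H](CC=C(C)C)ONc1ccccc1 | intermediate
4 | (3S)-3-hydroxy-6-methylhept-5-en-2-one | CC(=O)[C@H](CC=C(C)C)O | intermediate
5 | (3S)-3-(tert-butyldimethylsilyloxy)-6-methylhept-5-en-2-one | CC(=O)[C@H](CC=C(C)C)O[Si](C)(C)C(C)(C)C | intermediate
6 | trimethylsulfonium iodide | C[S+](C)C.[I-] | starting material
7 | (2R)-2-[(1S)-1-(tert-butyldimethylsilyloxy)-4-methylpent-3-en-1-yl]-2-methyloxirane | C1[C@@](C)(O1)[C@H](CC=C(C)C)O[Si](C)(C)C(C)(C)C | intermediate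
8 | (3R,4S)-4-(tert-butyldimethylsilyloxy)-1-(dimethylsulfonio)-3,7-dimethyloct-6-en-3-olate | C[S+](C)CC[C@@](C)([O-])[C@H](CC=C(C)C)O[Si](C)(C)C(C)(C)C | intermediate
9 | (3R,4S)-4-(tert-butyldimethylsilyloxy)-3,7-dimethylocta-1,6-dien-3-ol | C=C[C@@](C)(O)[C@H](CC=C(C)C)O[Si](C)(C)C(C)(C)C | intermediate
10 | (3R,4S)-3,7-dimethylocta-1,6-diene-3,4-diol | C=C[C@@](C)(O)[C@H](CC=C(C)C)O | intermediate
11 | p-coumaric acid, (E)-3-(4-hydroxyphenyl)prop-2-enoic acid | O=C(O)/C=C/c1ccc(O)cc1 | starting material
12 | tert-butyldimethylsilyl (E)-3-[4-(tert-butyldimethylsilyloxy)phenyl]prop-2-enoate | CC(C)(C)[Si](C)(C)OC(=O)/C=C/c1ccc(O[Si](C)(C)C(C)(C)C)cc1 | intermediate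
13 | (E)-3-[4-(tert-butyldimethylsilyloxy)phenyl]prop-2-enoic acid | OC(=O)/C=C/c1ccc(O[Si](C)(C)C(C)(C)C)cc1 | intermediate
14 | (3R,4S)-3-hydroxy-3,7-dimethylocta-1,6-dien-4-yl (E)-3-[4-(tert-butyldimethylsilyloxy)phenyl]prop-2-enoate | C=C[C@@](C)(O)[C@H](CC=C(C)C)OC(=O)/C=C/c1ccc(O[Si](C)(C)C(C)(C)C)cc1 | intermediate
15 | (3R,4S)-3-acetoxy-3,7-dimethylocta-1,6-dien-4-yl (E)-3-[4-(tert-butyldimethylsilyloxy)phenyl]prop-2-enoate | C=C[C@@](C)(OC(C)=O)[C@H](CC=C(C)C)OC(=O)/C=C/c1ccc(O[Si](C)(C)C(C)(C)C)cc1 | intermediate
16 | (3R,4S)-3-acetoxy-3,7-dimethylocta-1,6-dien-4-yl (E)-3-(4-hydroxyphenyl)prop-2-enoate | C=C[C@@](C)(OC(C)=O)[C@H](CC=C(C)C)OC(=O)/C=C/c1ccc(O)cc1 | target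

**Step count**

Total steps: 9. Longest linear sequence: 8 (steps 1, 2, 3, 4, 5, 7, 8, 9); step 6 is a one-step side branch.

**Steps most likely to fail**

Step 4 (key step). The first ylide addition may discriminate poorly between the two ketone faces, enolisation toward C4 may erode the existing stereocentre, or the second methylene transfer may stall at the hindered oxirane. The fallback sets out from 5 and comes back at 9. The vinyl group is delivered in one C–C bond-forming event by a weakly basic, non-chelated vinyl nucleophile (CH2=CHMgBr premixed with anhydrous CeCl3, THF, −78 °C), which should add with the same Felkin–Anh sense and give 9 directly. No new compound arises (F0). Any C3 epimer would be removed by chromatography at diol 10.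

Step 1. Oxidation may occur at the methyl rather than the internal α-carbon, the nitroso group may be attacked at nitrogen instead of oxygen, or nitrosobenzene may be consumed by double aminoxylation or an ene reaction with the prenyl alkene. The fallback does not set out from a numbered compound, because 1 and 2 are replaced by a purchased chiral building block; it comes back at 5. Methyl (2S)-oxirane-2-carboxylate F1 is opened at its CH2 by 2-methylprop-1-enylmagnesium bromide with catalytic CuI in THF at −40 °C to give methyl (2S)-2-hydroxy-5-methylhex-4-enoate F2, the stereocentre being carried over untouched. TBSCl and imidazole in DMF then give methyl (2S)-2-(tert-butyldimethylsilyloxy)-5-methylhex-4-enoate F3. MeNH(OMe)·HCl with i-PrMgCl in THF at −20 °C converts this into (2S)-2-(tert-butyldimethylsilyloxy)-N-methoxy-N,5-dimethylhex-4-enamide F4, and MeMgBr in THF at 0 °C delivers ketone 5.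

Step 8. Acetylation of the hindered tertiary carbinol next to the cinnamate may be slow, and a base-mediated 1,2-shift of the coumaroyl group would expose the secondary hydroxyl to acetylation and scramble the two esters. The fallback sets out from 9 and comes back at 15. The tertiary hydroxyl of 9 is acetylated before any other ester is present, as its lithium alkoxide (LiN(SiMe3)2, THF, −78 °C, then Ac2O), to give (3R,4S)-4-(tert-butyldimethylsilyloxy)-3,7-dimethylocta-1,6-dien-3-yl acetate F5. The silyl ether is removed under acidic conditions that should not promote acyl migration (HF·pyridine, THF/pyridine, 0 °C) to give (3R,4S)-4-hydroxy-3,7-dimethylocta-1,6-dien-3-yl acetate F6. This is esterified at once with acid 13 (EDC·HCl, DMAP, CH2Cl2, 0 °C) to give 15.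

**Further compounds**

F0 | step 4 | none | none
F1 | step 1 | methyl (2S)-oxirane-2-carboxylate (purchased) | COC(=O)[C@@H]1CO1
F2 | step 1 | methyl (2S)-2-hydroxy-5-methylhex-4-enoate | COC(=O)[C@H](CC=C(C)C)O
F3 | step 1 | methyl (2S)-2-(tert-butyldimethylsilyloxy)-5-methylhex-4-enoate | COC(=O)[C@H](CC=C(C)C)O[Si](C)(C)C(C)(C)C
F4 | step 1 | (2S)-2-(tert-butyldimethylsilyloxy)-N-methoxy-N,5-dimethylhex-4-enamide | CON(C)C(=O)[C@H](CC=C(C)C)O[Si](C)(C)C(C)(C)C
F5 | step 8 | (3R,4S)-4-(tert-butyldimethylsilyloxy)-3,7-dimethylocta-1,6-dien-3-yl acetate | C=C[C@@](C)(OC(C)=O)[C@H](CC=C(C)C)O[Si](C)(C)C(C)(C)C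
F6 | step 8 | (3R,4S)-4-hydroxy-3,7-dimethylocta-1,6-dien-3-yl acetate | C=C[C@@](C)(OC(C)=O)[C@H](CC=C(C)C)O
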